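## Retrosynthetic overview

1. Asperimide C (23) comes from the fully protected compound 22 by one fluoride-mediated removal of the aryl TIPS ether, the alkyl TBS ether and the N-SEM group.
2. Key late disconnection: the benzylic CH2–C(maleimide) bond, made by Negishi coupling of a chroman-7-ylmethylzinc chloride (from chloride 12) with the bromo(aryl)maleimide 20; each fragment carries 14 of the 28 skeletal atoms.
3. Fragment 20: mono-Suzuki coupling of N-SEM-2,3-dibromomaleimide 16 (maleic anhydride → dibromoanhydride → imide ring → N-SEM) with aryl boronate 19 (from 4-bromophenol).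
4. Fragment 12: 3-bromophenol → ortho-formylation → isobutenyl Grignard addition and oxa-6π closure (pyran ring) → Jacobsen epoxidation (sets C-3) → hydride opening at C-4 → TBS ether → Br to CH2OH to CH2Cl.
5. Ring order: pyran ring of the chroman (step 2), imide ring (step 9), then the two halves are joined (step 14).

Assumption: the stereocentre in the target SMILES is (S) at C-3 of the chroman. C1 reagents (paraformaldehyde, DMF) and protecting-group reagents are treated as reagents, not starting materials.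

## Route

**Step 1**
Reactants: 1 3-bromophenol
Product: 2 4-bromo-2-hydroxybenzaldehyde
Conditions: MgCl2, Et3N, (CH2O)n, MeCN, reflux; 1 M HCl work-up
Reagents that add atoms: paraformaldehyde (as formaldehyde), C=O
Why: Casnati–Skattebøl magnesium-phenoxide ortho-formylation is ortho-specific and takes the unhindered ortho site para to bromine, which fixes the later C-4/C-7 relationship of the chroman.

**Step 2**
Reactants: 2 4-bromo-2-hydroxybenzaldehyde; 3 2-methylprop-1-en-1-ylmagnesium bromide
Product: 5 7-bromo-2,2-dimethyl-2H-chromene, via allylic alcohol 4 (not isolated)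
Conditions: 3 (2.3 equiv), THF, 0 °C → rt; aq. NH4Cl; crude 4, p-TsOH (5 mol%), toluene, rt → 50 °C
Reagents that add atoms: none
Why: Grignard 1,2-addition (the first equivalent is consumed by the phenol) gives the o-hydroxybenzylic allylic alcohol, which on acid-catalysed dehydration forms an o-quinone methide that closes by oxa-6π electrocyclisation to the 2H-chromene.

**Step 3**
Reactants: 5 7-bromo-2,2-dimethyl-2H-chromene
Product: 6 (3S,4S)-7-bromo-3,4-epoxy-2,2-dimethylchromane
Conditions: (S,S)-Jacobsen Mn(salen)Cl (4 mol%), 4-phenylpyridine N-oxide (20 mol%), aq. NaOCl (pH 11.3), CH2Cl2, 0 °C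
Reagents that add atoms: sodium hypochlorite, [Na+].[O-]Cl
Why: Jacobsen–Katsuki epoxidation is at its best with 2,2-dimethylchromenes (typically ≥95% ee), and the (S,S)-catalyst delivers oxygen to the face that gives the (3S,4S)-epoxide, which sets C-3 as S.

**Step 4**
Reactants: 6 (3S,4S)-7-bromo-3,4-epoxy-2,2-dimethylchromane
Product: 7 (3S)-7-bromo-2,2-dimethylchroman-3-ol
Conditions: LiAlH4, THF, 0 °C; Fieser work-up
Reagents that add atoms: none
Why: SN2 hydride opening of the epoxide occurs at benzylic C-4 because C-3 is neopentyl-like and shielded by the gem-dimethyl group, so the C-3–O bond is untouched and C-3 stays S (the aryl bromide survives at 0 °C).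

**Step 5**
Reactants: 7 (3S)-7-bromo-2,2-dimethylchroman-3-ol
Product: 8 (3S)-7-bromo-3-(tert-butyldimethylsilyloxy)-2,2-dimethylchromane
Conditions: TBSOTf, 2,6-lutidine, CH2Cl2, 0 °C
Reagents that add atoms: tert-butyldimethylsilyl trifluoromethanesulfonate (TBSOTf), CC(C)(C)[Si](C)(C)OS(=O)(=O)C(F)(F)F
Why: Silyl ether formation with the reactive silyl triflate overcomes the hindrance of the secondary alcohol next to the quaternary carbon and masks it for the organolithium and organozinc steps.

**Step 6**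
Reactants: 8 (3S)-7-bromo-3-(tert-butyldimethylsilyloxy)-2,2-dimethylchromane
Product: 11 [(3S)-3-(tert-butyldimethylsilyloxy)-2,2-dimethylchroman-7-yl]methanol, via aryllithium 9 (not isolated), via aldehyde 10 (not isolated)
Conditions: n-BuLi, THF, −78 °C; DMF, −78 → 0 °C; then MeOH, NaBH4, 0 °C
Reagents that add atoms: N,N-dimethylformamide (DMF), CN(C)C=O; n-butyllithium, [Li]CCCC (Li in 9 only)
Why: Bromine–lithium exchange followed by Bouveault formylation with DMF and in-situ borohydride reduction converts Ar–Br into Ar–CH2OH in one pot without affecting the silyl ether or the stereocentre.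

**Step 7**
Reactants: 11 [(3S)-3-(tert-butyldimethylsilyloxy)-2,2-dimethylchroman-7-yl]methanol
Product: 12 (3S)-3-(tert-butyldimethylsilyloxy)-7-(chloromethyl)-2,2-dimethylchromane
Conditions: PPh3, NCS, CH2Cl2, 0 °C → rt
Reagents that add atoms: N-chlorosuccinimide (NCS), O=C1CCC(=O)N1Cl
Why: Appel-type chlorination via the alkoxyphosphonium salt turns the primary benzylic alcohol into the chloride under neutral conditions that leave the TBS ether intact.

**Step 8**
Reactants: 13 maleic anhydride
Product: 14 2,3-dibromomaleic anhydride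
Conditions: Br2 (2.1 equiv), AlCl3 (cat.), neat, sealed tube, 120 °C
Reagents that add atoms: bromine, BrBr
Why: Two rounds of Lewis-acid-assisted bromine addition and HBr elimination give the vinylic dibromide.

**Step 9**
Reactants: 14 2,3-dibromomaleic anhydride
Product: 15 2,3-dibromomaleimide
Conditions: NH4OAc, AcOH, reflux
Reagents that add atoms: ammonium acetate, [NH4+].CC(=O)[O-]
Why: Ammonolysis of the anhydride to the amic acid and cyclodehydration in hot acetic acid form the imide ring.

**Step 10**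
Reactants: 15 2,3-dibromomaleimide
Product: 16 3,4-dibromo-1-{[2-(trimethylsilyl)ethoxy]methyl}-1H-pyrrole-2,5-dione
Conditions: SEMCl, K2CO3, acetone, 0 °C → rt
Reagents that add atoms: 2-(trimethylsilyl)ethoxymethyl chloride (SEMCl), C[Si](C)(C)CCOCCl
Why: N-alkylation of the acidic imide with the reactive chloromethyl ether removes the N–H that would quench the zinc reagent and installs a fluoride-labile group.

**Step 11**
Reactants: 17 4-bromophenol
Product: 18 (4-bromophenoxy)triisopropylsilane
Conditions: TIPSCl, imidazole, DMF, rt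
Reagents that add atoms: triisopropylsilyl chloride (TIPSCl), CC(C)[Si](Cl)(C(C)C)C(C)C
Why: Imidazole-promoted silylation gives a bulky aryl silyl ether that survives the basic Suzuki conditions.

**Step 12**
Reactants: 18 (4-bromophenoxy)triisopropylsilane
Product: 19 4,4,5,5-tetramethyl-2-[4-(triisopropylsilyloxy)phenyl]-1,3,2-dioxaborolane
Conditions: B2pin2, PdCl2(dppf) (3 mol%), KOAc, 1,4-dioxane, 85 °C
Reagents that add atoms: bis(pinacolato)diboron (B2pin2), CC1(C)OB(OC1(C)C)B1OC(C)(C)C(C)(C)O1
Why: Miyaura borylation converts the aryl bromide into a chromatographable pinacol boronate under weakly basic conditions.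

**Step 13**
Reactants: 16 3,4-dibromo-1-{[2-(trimethylsilyl)ethoxy]methyl}-1H-pyrrole-2,5-dione; 19 4,4,5,5-tetramethyl-2-[4-(triisopropylsilyloxy)phenyl]-1,3,2-dioxaborolane
Product: 20 3-bromo-4-[4-(triisopropylsilyloxy)phenyl]-1-{[2-(trimethylsilyl)ethoxy]methyl}-1H-pyrrole-2,5-dione
Conditions: 16 (1.5 equiv), Pd(PPh3)4 (5 mol%), K3PO4, dioxane/H2O (10:1), 60 °C
Reagents that add atoms: none
Why: Suzuki–Miyaura mono-coupling is favoured because the first aryl group makes the remaining C–Br bond more electron-rich and hindered, and the dibromide is used in excess.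

**Step 14**
Reactants: 12 (3S)-3-(tert-butyldimethylsilyloxy)-7-(chloromethyl)-2,2-dimethylchromane; 20 3-bromo-4-[4-(triisopropylsilyloxy)phenyl]-1-{[2-(trimethylsilyl)ethoxy]methyl}-1H-pyrrole-2,5-dione
Product: 22 3-{[(3S)-3-(tert-butyldimethylsilyloxy)-2,2-dimethylchroman-7-yl]methyl}-4-[4-(triisopropylsilyloxy)phenyl]-1-{[2-(trimethylsilyl)ethoxy]methyl}-1H-pyrrole-2,5-dione, via benzylzinc chloride 21 (not isolated)
Conditions: Zn dust (BrCH2CH2Br/TMSCl-activated), LiCl, THF, 25 °C; then 20 (0.8 equiv), Pd(OAc)2 (2 mol%), SPhos (4 mol%), THF, 25 °C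
Reagents that add atoms: zinc dust, [Zn] (Zn in 21 only)
Why: LiCl-mediated zinc insertion into the benzylic chloride gives a functional-group-tolerant benzylzinc reagent that undergoes Negishi coupling with the activated vinylic bromide of the maleimide, joining the two halves without touching the remote stereocentre.

**Step 15**
Reactants: 22 3-{[(3S)-3-(tert-butyldimethylsilyloxy)-2,2-dimethylchroman-7-yl]methyl}-4-[4-(triisopropylsilyloxy)phenyl]-1-{[2-(trimethylsilyl)ethoxy]methyl}-1H-pyrrole-2,5-dione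
Product: 23 Asperimide C
Conditions: TBAF (6 equiv), THF, argon, 0 → 45 °C; sat. aq. NH4Cl
Reagents that add atoms: none
Why: Fluoride cleaves both Si–O bonds and attacks the SEM silicon, whose fragmentation (ethene and formaldehyde) releases the imide N–H, a global desilylation that does not involve the C-3 stereocentre.

## Compound list

1 | 3-bromophenol | Oc1cccc(Br)c1 | starting material
2 | 4-bromo-2-hydroxybenzaldehyde | O=Cc1ccc(Br)cc1O | intermediate
3 | 2-methylprop-1-en-1-ylmagnesium bromide (THF solution) | CC(C)=C[Mg]Br | starting material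
4 | 5-bromo-2-(1-hydroxy-3-methylbut-2-en-1-yl)phenol (racemic, formed in situ) | CC(C)=CC(O)c1ccc(Br)cc1O | intermediate
5 | 7-bromo-2,2-dimethyl-2H-chromene | CC1(C)Oc2cc(Br)ccc2C=C1 | intermediate
6 | (3S,4S)-7-bromo-3,4-epoxy-2,2-dimethylchromane (cis-fused epoxide) | CC1(C)Oc2cc(Br)ccc2[C@@H]3O[C@H]13 | intermediate
7 | (3S)-7-bromo-2,2-dimethylchroman-3-ol | CC1(C)Oc2cc(Br)ccc2C[C@@H]1O | intermediate
8 | (3S)-7-bromo-3-(tert-butyldimethylsilyloxy)-2,2-dimethylchromane | CC1(C)Oc2cc(Br)ccc2C[C@@H]1O[Si](C)(C)C(C)(C)C | intermediate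
9 | [(3S)-3-(tert-butyldimethylsilyloxy)-2,2-dimethylchroman-7-yl]lithium (formed in situ) | CC1(C)Oc2cc([Li])ccc2C[C@@H]1O[Si](C)(C)C(C)(C)C | intermediate
10 | (3S)-3-(tert-butyldimethylsilyloxy)-2,2-dimethylchromane-7-carbaldehyde (formed in situ) | CC1(C)Oc2cc(C=O)ccc2C[C@@H]1O[Si](C)(C)C(C)(C)C | intermediate
11 | [(3S)-3-(tert-butyldimethylsilyloxy)-2,2-dimethylchroman-7-yl]methanol | CC1(C)Oc2cc(CO)ccc2C[C@@H]1O[Si](C)(C)C(C)(C)C | intermediate
12 | (3S)-3-(tert-butyldimethylsilyloxy)-7-(chloromethyl)-2,2-dimethylchromane | CC1(C)Oc2cc(CCl)ccc2C[C@@H]1O[Si](C)(C)C(C)(C)C | intermediate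
13 | maleic anhydride | O=C1OC(=O)C=C1 | starting material
14 | 2,3-dibromomaleic anhydride | O=C1OC(=O)C(Br)=C1Br | intermediate
15 | 2,3-dibromomaleimide (3,4-dibromo-1H-pyrrole-2,5-dione) | O=C1NC(=O)C(Br)=C1Br | intermediate
16 | 3,4-dibromo-1-{[2-(trimethylsilyl)ethoxy]methyl}-1H-pyrrole-2,5-dione | O=C1N(COCC[Si](C)(C)C)C(=O)C(Br)=C1Br | intermediate
17 | 4-bromophenol | Oc1ccc(Br)cc1 | starting material
18 | (4-bromophenoxy)triisopropylsilane | CC(C)[Si](Oc1ccc(Br)cc1)(C(C)C)C(C)C | intermediate
19 | 4,4,5,5-tetramethyl-2-[4-(triisopropylsilyloxy)phenyl]-1,3,2-dioxaborolane | CC(C)[Si](Oc1ccc(cc1)B1OC(C)(C)C(C)(C)O1)(C(C)C)C(C)C | intermediate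
20 | 3-bromo-4-[4-(triisopropylsilyloxy)phenyl]-1-{[2-(trimethylsilyl)ethoxy]methyl}-1H-pyrrole-2,5-dione | O=C1N(COCC[Si](C)(C)C)C(=O)C(c2ccc(O[Si](C(C)C)(C(C)C)C(C)C)cc2)=C1Br | intermediate
21 | {[(3S)-3-(tert-butyldimethylsilyloxy)-2,2-dimethylchroman-7-yl]methyl}zinc chloride (formed in situ) | CC1(C)Oc2cc(C[Zn]Cl)ccc2C[C@@H]1O[Si](C)(C)C(C)(C)C | intermediate
22 | 3-{[(3S)-3-(tert-butyldimethylsilyloxy)-2,2-dimethylchroman-7-yl]methyl}-4-[4-(triisopropylsilyloxy)phenyl]-1-{[2-(trimethylsilyl)ethoxy]methyl}-1H-pyrrole-2,5-dione | CC1(C)Oc2cc(CC3=C(c4ccc(O[Si](C(C)C)(C(C)C)C(C)C)cc4)C(=O)N(COCC[Si](C)(C)C)C3=O)ccc2C[C@@H]1O[Si](C)(C)C(C)(C)C | intermediate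
23 | Asperimide C, 3-{[(3S)-3-hydroxy-2,2-dimethylchroman-7-yl]methyl}-4-(4-hydroxyphenyl)-1H-pyrrole-2,5-dione | CC1(C)Oc2cc(CC3=C(c4ccc(O)cc4)C(=O)NC3=O)ccc2C[C@@H]1O | target

## Step count and risks

Total step count: 15.
Longest linear sequence: 9 steps (steps 1–7, 14, 15). The other branches are 6 steps (8, 9, 10, 13, 14, 15) and 5 steps (11, 12, 13, 14, 15).

The three steps most likely to fail:

**Step 13 (mono-Suzuki on the dibromide).** The risks are bis-arylation and attack of aqueous base on the C–Br bonds. The fallback reverses the order of the two couplings. It sets out from 16, which is treated in 1.5-fold excess under anhydrous, base-free Negishi conditions (Pd(PPh3)4, THF, 0 °C) with the zinc reagent 21, made from 12 as in step 14. This gives 3-bromo-4-{[(3S)-3-(tert-butyldimethylsilyloxy)-2,2-dimethylchroman-7-yl]methyl}-1-{[2-(trimethylsilyl)ethoxy]methyl}-1H-pyrrole-2,5-dione F1. The aryl group is then introduced last, by Suzuki coupling of the monobromide with boronate 19 (PdCl2(dppf), K3PO4, dioxane/H2O, 70 °C), where over-arylation is impossible. The sequence comes back to the route at 22.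

**Step 14 (zinc insertion and Negishi coupling).** The risks are Wurtz dimerisation of the benzylic zinc reagent and reduction of 20 instead of coupling. The fallback replaces the in-situ zinc reagent with an isolable boron nucleophile. It sets out from 12: Pd-catalysed borylation of the benzylic chloride (B2pin2, Pd2(dba)3, P(4-MeOC6H4)3, KOAc, toluene, 50 °C) gives 2-{[(3S)-3-(tert-butyldimethylsilyloxy)-2,2-dimethylchroman-7-yl]methyl}-4,4,5,5-tetramethyl-1,3,2-dioxaborolane F2. After purification this is joined to 20 by sp3–sp2 Suzuki–Miyaura coupling (Pd(OAc)2/SPhos, K3PO4, toluene/H2O, 80 °C), coming back to the route at 22.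

**Step 15 (one-pot fluoride deprotection).** The risks are incomplete N-SEM cleavage and base-induced isomerisation or oxidation at the benzylic maleimide position. The fallback stages the deprotection under acidic conditions. It sets out from 22: HF·pyridine (THF/pyridine, 0 °C → rt) removes both silyl ethers to give 3-{[(3S)-3-hydroxy-2,2-dimethylchroman-7-yl]methyl}-4-(4-hydroxyphenyl)-1-{[2-(trimethylsilyl)ethoxy]methyl}-1H-pyrrole-2,5-dione F3. BF3·OEt2 (CH2Cl2, 0 °C) then fragments the SEM group to 1-(hydroxymethyl)-3-{[(3S)-3-hydroxy-2,2-dimethylchroman-7-yl]methyl}-4-(4-hydroxyphenyl)-1H-pyrrole-2,5-dione F4. This loses formaldehyde on brief treatment with aqueous NH3 in MeOH at rt, coming back to the route at 23.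

## Further compounds

F1 | step 13 | 3-bromo-4-{[(3S)-3-(tert-butyldimethylsilyloxy)-2,2-dimethylchroman-7-yl]methyl}-1-{[2-(trimethylsilyl)ethoxy]methyl}-1H-pyrrole-2,5-dione | CC1(C)Oc2cc(CC3=C(Br)C(=O)N(COCC[Si](C)(C)C)C3=O)ccc2C[C@@H]1O[Si](C)(C)C(C)(C)C
F2 | step 14 | 2-{[(3S)-3-(tert-butyldimethylsilyloxy)-2,2-dimethylchroman-7-yl]methyl}-4,4,5,5-tetramethyl-1,3,2-dioxaborolane | CC1(C)Oc2cc(CB3OC(C)(C)C(C)(C)O3)ccc2C[C@@H]1O[Si](C)(C)C(C)(C)C
F3 | step 15 | 3-{[(3S)-3-hydroxy-2,2-dimethylchroman-7-yl]methyl}-4-(4-hydroxyphenyl)-1-{[2-(trimethylsilyl)ethoxy]methyl}-1H-pyrrole-2,5-dione | CC1(C)Oc2cc(CC3=C(c4ccc(O)cc4)C(=O)N(COCC[Si](C)(C)C)C3=O)ccc2C[C@@H]1O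
F4 | step 15 | 1-(hydroxymethyl)-3-{[(3S)-3-hydroxy-2,2-dimethylchroman-7-yl]methyl}-4-(4-hydroxyphenyl)-1H-pyrrole-2,5-dione | CC1(C)Oc2cc(CC3=C(c4ccc(O)cc4)C(=O)N(CO)C3=O)ccc2C[C@@H]1O
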